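Longipinane numbering is used: C1 ketone, C2=C3 enone (C3–CH3), bridgeheads C4 and C11, one-carbon bridges C5 and C10, C6 quaternary, C7–OAc, C9–OAng. Everything rests on cutting ring A, the 3-methylcyclohex-2-enone C1–C5/C11, at C2=C3 and at C4–C5, the bond it shares with the seven-membered ring C4–C10. One amine-mediated intramolecular Robinson annulation of an open-chain hydroxy enone/methyl ketone forms both: 7-exo Michael addition makes C4–C5 and the cycloheptane, aldol condensation makes C2=C3 and ring A. The cyclobutane bond C10–C11 is closed afterwards by oxidative coupling of two enolates. C6/C7 come from an iridium-catalysed tert-(hydroxy)prenylation, C9 from an Evans–Tishchenko reduction.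

Key step: step 8

Remark 1: the carbon that becomes C10 enters racemic in step 1 and is carried as a mixture of two epimers up to compound 16; step 11 planarises it as an enolate, so both epimers converge, and the SMILES leave this centre undefined.
Remark 2: the iridium-catalysed coupling of step 4 is taken to run through the (E)-σ-allyl iridium species and a chair-like transition state (anti diol); (S)-Tol-BINAP is assumed to be the ligand antipode that gives (2R,3R)-7.

Step 1
Reactants: 1 ethyl 3-oxopentanoate; 2 3-bromo-2-methylprop-1-ene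
Product: 3 ethyl 4,6-dimethyl-3-oxohept-6-enoate (racemic)
Conditions: NaH, THF, 0 °C; n-BuLi, 0 °C; then 2, 0 °C to rt
Reagents that add atoms: none
Why: Huckin–Weiler dianion alkylation, in which the more reactive γ-carbanion of the β-keto ester dianion is alkylated by the allylic bromide; the new centre (future C10) is racemic and is erased later.

Step 2
Reactants: 3 ethyl 4,6-dimethyl-3-oxohept-6-enoate
Product: 4 ethyl 2-[2-(4-methylpent-4-en-2-yl)-1,3-dioxolan-2-yl]acetate (racemic)
Conditions: 1,2-bis(trimethylsilyloxy)ethane, TMSOTf (cat.), CH2Cl2, −78 to −20 °C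
Reagents that add atoms: 1,2-bis(trimethylsilyloxy)ethane, C[Si](C)(C)OCCO[Si](C)(C)C
Why: Noyori ketalisation masks the future C9 ketone under conditions mild enough to leave the 1,1-disubstituted alkene in place.

Step 3
Reactants: 4 ethyl 2-[2-(4-methylpent-4-en-2-yl)-1,3-dioxolan-2-yl]acetate
Product: 5 2-[2-(4-methylpent-4-en-2-yl)-1,3-dioxolan-2-yl]ethan-1-ol (racemic)
Conditions: LiAlH4, Et2O, 0 °C
Reagents that add atoms: none
Why: hydride reduction of the ester to the primary alcohol (future C7), to which dioxolane and alkene are inert.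

Step 4
Reactants: 5 2-[2-(4-methylpent-4-en-2-yl)-1,3-dioxolan-2-yl]ethan-1-ol; 6 2-ethenyl-2-methyloxirane (isoprene monoxide, racemic)
Product: 7 (2R,3R)-2-ethenyl-2-methyl-4-[2-(4-methylpent-4-en-2-yl)-1,3-dioxolan-2-yl]butane-1,3-diol (two epimers at the pentenyl CH–CH3)
Conditions: [Ir(cod)Cl]2 (2.5 mol%), (S)-Tol-BINAP, 4-cyano-3-nitrobenzoic acid, allyl acetate (forms the cyclometalated π-allyl iridium C,O-benzoate), K3PO4 (5 mol%), THF, 60 °C
Reagents that add atoms: none
Why: Krische tert-(hydroxy)prenylation (redox-triggered carbonyl addition): the primary alcohol is dehydrogenated to the aldehyde, which is attacked by the (E)-σ-allyl iridium species from isoprene monoxide through a closed chair transition state, so the quaternary C6 and the carbinol C7 are set together, anti, under control of the chiral ligand.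

Step 5
Reactants: 7 (2R,3R)-2-ethenyl-2-methyl-4-[2-(4-methylpent-4-en-2-yl)-1,3-dioxolan-2-yl]butane-1,3-diol
Product: 8 (2S,3R)-2-ethenyl-3-hydroxy-2-methyl-4-[2-(4-methylpent-4-en-2-yl)-1,3-dioxolan-2-yl]butanal
Conditions: TEMPO (10 mol%), PhI(OAc)2, CH2Cl2, rt
Reagents that add atoms: none
Why: oxoammonium oxidation is selective for the primary over the secondary hydroxyl, and the α-quaternary aldehyde cannot epimerise.

Step 6
Reactants: 8 (2S,3R)-2-ethenyl-3-hydroxy-2-methyl-4-[2-(4-methylpent-4-en-2-yl)-1,3-dioxolan-2-yl]butanal; 9 1-(triphenyl-λ5-phosphanylidene)propan-2-one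
Product: 10 (3E,5R,6R)-5-ethenyl-6-hydroxy-5-methyl-7-[2-(4-methylpent-4-en-2-yl)-1,3-dioxolan-2-yl]hept-3-en-2-one
Conditions: toluene, 90 °C
Reagents that add atoms: none
Why: Wittig olefination with a stabilised ylide should give the (E)-enone (C5=C11–C1–C2 of the target) and touches only the aldehyde.

Step 7
Reactants: 10 (3E,5R,6R)-5-ethenyl-6-hydroxy-5-methyl-7-[2-(4-methylpent-4-en-2-yl)-1,3-dioxolan-2-yl]hept-3-en-2-one
Product: 12 (3E,5S,6R)-6-hydroxy-5-(hydroxymethyl)-5-methyl-7-[2-(4-oxopentan-2-yl)-1,3-dioxolan-2-yl]hept-3-en-2-one, via keto aldehyde 11 (not isolated)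
Conditions: O3, CH2Cl2/MeOH, −78 °C (Sudan red 7B as end-point indicator); Me2S; then NaBH(OAc)3, AcOH, rt
Reagents that add atoms: ozone, [O-][O+]=O
Why: ozonolysis cleaves the two electron-rich alkenes faster than the deactivated enone double bond, giving the methyl ketone (C3) and a neopentyl aldehyde, and the β-hydroxyl then directs NaBH(OAc)3 to reduce only that aldehyde to the C6 hydroxymethyl group.

Step 8
Reactants: 12 (3E,5S,6R)-6-hydroxy-5-(hydroxymethyl)-5-methyl-7-[2-(4-oxopentan-2-yl)-1,3-dioxolan-2-yl]hept-3-en-2-one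
Product: 14 7-hydroxy-6-(hydroxymethyl)-10,11-secolongipin-2-en-1-one 9-(ethane-1,2-diyl ketal), H-4/H-5 cis, C6 hydroxymethyl cis to the C5–C11 bond, C7–OH cis to the C6 methyl, via Michael adduct 13 (not isolated)
Conditions: 9-amino(9-deoxy)epi-quinine (20 mol%), AcOH (40 mol%), toluene, 50 °C
Reagents that add atoms: none
Why: The primary amine (as its acetate salt) turns the enone into its iminium ion and the distal methyl ketone into its enamines; only the internal enamine carbon C4 can reach the β-carbon C5, and its 7-exo-trig Michael addition forms C4–C5, closes the seven-membered ring and gives diketone 13 (the terminal enamine would need a nine-membered ring). The amine then forms the enamine of the less hindered C1 acetyl group (flanked by CH3 and CH2), whose carbon C2 adds to the α-branched ketone C3 in a 6-(enolexo)-exo-trig aldol closure, and loss of water gives the C2=C3 enone of ring A; enolate conditions would instead attack the less hindered carbonyl and give the regioisomeric enone, which is why amine catalysis is chosen. The closest known reaction type is the amine-catalysed intramolecular Michael addition/aldol condensation (Robinson annulation, including cinchona primary amine aldolisations of 1,5-diketones). C5 is set in the Michael step by the face of the iminium ion that is attacked, which is controlled by the chiral amine together with the C6/C7 stereocentres of the tether (the C7 hydroxyl and the C6 hydroxymethyl can both stand axial in the chair-like seven-membered transition state that keeps the enone equatorial). C4 stays epimerisable through the dienamine and should settle cis to H-5, because only the cis ring fusion lets the C4–C10 bond stand pseudo-axial next to the C3 methyl (allylic 1,2-strain) while the bulky C6 stays equatorial. The step needs the C9 ketone to stay masked as the dioxolane, since the free 1,4-diketone would close to a cyclopentenone.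

Step 9
Reactants: 14 7-hydroxy-6-(hydroxymethyl)-10,11-secolongipin-2-en-1-one 9-(ethane-1,2-diyl ketal)
Product: 15 6-[(tert-butyldiphenylsilyloxy)methyl]-7-hydroxy-10,11-secolongipin-2-en-1-one 9-(ethane-1,2-diyl ketal)
Conditions: tert-butyl(chloro)diphenylsilane, imidazole, CH2Cl2, 0 °C
Reagents that add atoms: tert-butyl(chloro)diphenylsilane, CC(C)(C)[Si](Cl)(c1ccccc1)c1ccccc1
Why: the bulky silyl chloride should react only at the primary hydroxyl, which keeps this hydroxyl from forming a hemiketal with the C9 ketone and leaves C7–OH free for steps 11 and 12.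

Step 10
Reactants: 15 6-[(tert-butyldiphenylsilyloxy)methyl]-7-hydroxy-10,11-secolongipin-2-en-1-one 9-(ethane-1,2-diyl ketal)
Product: 16 6-[(tert-butyldiphenylsilyloxy)methyl]-7-hydroxy-10,11-secolongipin-2-ene-1,9-dione
Conditions: PPTS, acetone/H2O, 50 °C
Reagents that add atoms: water, O
Why: mild acid hydrolysis of the dioxolane frees the C9 ketone, now harmless because the methyl ketone has been consumed, without cleaving the silyl ether or dehydrating the β-hydroxy ketone.

Step 11
Reactants: 16 6-[(tert-butyldiphenylsilyloxy)methyl]-7-hydroxy-10,11-secolongipin-2-ene-1,9-dione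
Product: 17 6-[(tert-butyldiphenylsilyloxy)methyl]-7-hydroxylongipin-2-ene-1,9-dione (cyclobutane closed; C4, C5, C10, C11 as in the target)
Conditions: LiN(iPr)2 (3.3 equiv), THF, −78 °C (16 added to the base); then CuCl2 (2.2 equiv) in DMF, −78 to 0 °C
Reagents that add atoms: none
Why: Saegusa-type intramolecular oxidative coupling of two lithium enolates: the base removes the α′-proton at C11 of the enone (kinetic cross-conjugated dienolate) and, with the neighbouring C7 lithium alkoxide disfavouring enolisation toward C8, the C10 proton of the C9 ketone (both C10 epimers converge), and one-electron oxidation by CuCl2 joins C10 to C11, the cis ring fusion allowing only one cage, so both new stereocentres are fixed by the ring system.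

Step 12
Reactants: 17 6-[(tert-butyldiphenylsilyloxy)methyl]-7-hydroxylongipin-2-ene-1,9-dione
Product: 18 7-acetoxy-6-[(tert-butyldiphenylsilyloxy)methyl]-9-hydroxylongipin-2-en-1-one (C9–OH trans to C7–OAc)
Conditions: CH3CHO (8 equiv), SmI2 (30 mol%), THF, −10 °C
Reagents that add atoms: acetaldehyde, CC=O
Why: Evans–Tishchenko reduction: the hemiacetal of C7–OH with acetaldehyde delivers its hydride within a samarium chelate to the C9 ketone from the face of the C7 oxygen, which sets C9 anti to C7, leaves the acetate on O-7 and the new C9 hydroxyl free, and does not touch the enone.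

Step 13
Reactants: 18 7-acetoxy-6-[(tert-butyldiphenylsilyloxy)methyl]-9-hydroxylongipin-2-en-1-one
Product: 19 7-acetoxy-9-hydroxy-6-(hydroxymethyl)longipin-2-en-1-one
Conditions: HF·pyridine, pyridine, THF, 0 °C to rt
Reagents that add atoms: none
Why: fluoride cleavage of the silyl ether in a weakly acidic medium, which should leave acetate and enone intact and suppress 1,3-acetyl migration.

Step 14
Reactants: 19 7-acetoxy-9-hydroxy-6-(hydroxymethyl)longipin-2-en-1-one; 20 angelic acid, (Z)-2-methylbut-2-enoic acid
Product: 22 (4R,5S,6S,7R,9R,10R,11R)-7-acetoxy-9-angeloyloxy-6-(angeloyloxymethyl)longipin-2-en-1-one (CNP0364726.1), via angelic 2,4,6-trichlorobenzoic anhydride 21 (not isolated)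
Conditions: 20 (3 equiv), 2,4,6-trichlorobenzoyl chloride (3 equiv), Et3N (4 equiv), toluene, rt; then 19 (1 equiv), 80 °C
Reagents that add atoms: angelic acid (second equivalent of 20), C/C=C(/C)C(=O)O
Why: Yamaguchi-type acylation in which two equivalents of the preformed mixed anhydride 21 transfer one angeloyl group each to the primary C6 hydroxymethyl and to the hindered secondary C9 hydroxyl; run without a nucleophilic catalyst, it should avoid Z-to-E isomerisation to the tiglate.

Compound list
1 | ethyl 3-oxopentanoate | CCC(=O)CC(=O)OCC | starting material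
2 | 3-bromo-2-methylprop-1-ene | CC(=C)CBr | starting material
3 | ethyl 4,6-dimethyl-3-oxohept-6-enoate (racemic) | CCOC(=O)CC(=O)C(C)CC(C)=C | intermediate
4 | ethyl 2-[2-(4-methylpent-4-en-2-yl)-1,3-dioxolan-2-yl]acetate (racemic) | CCOC(=O)CC1(OCCO1)C(C)CC(C)=C | intermediate
5 | 2-[2-(4-methylpent-4-en-2-yl)-1,3-dioxolan-2-yl]ethan-1-ol (racemic) | OCCC1(OCCO1)C(C)CC(C)=C | intermediate
6 | 2-ethenyl-2-methyloxirane (isoprene monoxide) | CC1(CO1)C=C | starting material
7 | (2R,3R)-2-ethenyl-2-methyl-4-[2-(4-methylpent-4-en-2-yl)-1,3-dioxolan-2-yl]butane-1,3-diol | OC[C@@](C)(C=C)[C@H](O)CC1(OCCO1)C(C)CC(C)=C | intermediate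
8 | (2S,3R)-2-ethenyl-3-hydroxy-2-methyl-4-[2-(4-methylpent-4-en-2-yl)-1,3-dioxolan-2-yl]butanal | O=C[C@@](C)(C=C)[C@H](O)CC1(OCCO1)C(C)CC(C)=C | intermediate
9 | 1-(triphenyl-λ5-phosphanylidene)propan-2-one | CC(=O)C=P(c1ccccc1)(c1ccccc1)c1ccccc1 | starting material
10 | (3E,5R,6R)-5-ethenyl-6-hydroxy-5-methyl-7-[2-(4-methylpent-4-en-2-yl)-1,3-dioxolan-2-yl]hept-3-en-2-one | CC(=O)/C=C/[C@@](C)(C=C)[C@H](O)CC1(OCCO1)C(C)CC(C)=C | intermediate
11 | (2R,3E)-2-{(1R)-1-hydroxy-2-[2-(4-oxopentan-2-yl)-1,3-dioxolan-2-yl]ethyl}-2-methyl-5-oxohex-3-enal | CC(=O)/C=C/[C@@](C)(C=O)[C@H](O)CC1(OCCO1)C(C)CC(C)=O | intermediate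
12 | (3E,5S,6R)-6-hydroxy-5-(hydroxymethyl)-5-methyl-7-[2-(4-oxopentan-2-yl)-1,3-dioxolan-2-yl]hept-3-en-2-one | CC(=O)/C=C/[C@@](C)(CO)[C@H](O)CC1(OCCO1)C(C)CC(C)=O | intermediate
13 | Michael adduct: cycloheptane with C4 acetyl, C5 2-oxopropyl, C6 methyl/hydroxymethyl, C7 hydroxyl, C9 spiro-dioxolane, C10 methyl | OC[C@]1(C)[C@H](CC(C)=O)[C@H](C(C)=O)C(C)C2(OCCO2)C[C@H]1O | intermediate
14 | 7-hydroxy-6-(hydroxymethyl)-10,11-secolongipin-2-en-1-one 9-(ethane-1,2-diyl ketal); H-4/H-5 cis, C6 hydroxymethyl cis to C5–C11, C7–OH cis to C6 methyl, both C10 epimers | OC[C@]1(C)[C@@H]2CC(=O)C=C(C)[C@@H]2C(C)C3(OCCO3)C[C@H]1O | intermediate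
15 | 6-[(tert-butyldiphenylsilyloxy)methyl]-7-hydroxy-10,11-secolongipin-2-en-1-one 9-(ethane-1,2-diyl ketal) | CC(C)(C)[Si](c1ccccc1)(c1ccccc1)OC[C@]1(C)[C@@H]2CC(=O)C=C(C)[C@@H]2C(C)C3(OCCO3)C[C@H]1O | intermediate
16 | 6-[(tert-butyldiphenylsilyloxy)methyl]-7-hydroxy-10,11-secolongipin-2-ene-1,9-dione | CC(C)(C)[Si](c1ccccc1)(c1ccccc1)OC[C@]1(C)[C@@H]2CC(=O)C=C(C)[C@@H]2C(C)C(=O)C[C@H]1O | intermediate
17 | 6-[(tert-butyldiphenylsilyloxy)methyl]-7-hydroxylongipin-2-ene-1,9-dione | CC(C)(C)[Si](c1ccccc1)(c1ccccc1)OC[C@]1(C)[C@@H]2[C@H]3C(=O)C=C(C)[C@@H]2[C@@]3(C)C(=O)C[C@H]1O | intermediate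
18 | 7-acetoxy-6-[(tert-butyldiphenylsilyloxy)methyl]-9-hydroxylongipin-2-en-1-one (C9–OH trans to C7–OAc) | CC(C)(C)[Si](c1ccccc1)(c1ccccc1)OC[C@]1(C)[C@@H]2[C@H]3C(=O)C=C(C)[C@@H]2[C@@]3(C)[C@H](O)C[C@H]1OC(C)=O | intermediate
19 | 7-acetoxy-9-hydroxy-6-(hydroxymethyl)longipin-2-en-1-one | OC[C@]1(C)[C@@H]2[C@H]3C(=O)C=C(C)[C@@H]2[C@@]3(C)[C@H](O)C[C@H]1OC(C)=O | intermediate
20 | angelic acid, (Z)-2-methylbut-2-enoic acid | C/C=C(/C)C(=O)O | starting material
21 | angelic 2,4,6-trichlorobenzoic anhydride | C/C=C(/C)C(=O)OC(=O)c1c(Cl)cc(Cl)cc1Cl | intermediate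
22 | (4R,5S,6S,7R,9R,10R,11R)-7-acetoxy-9-angeloyloxy-6-(angeloyloxymethyl)longipin-2-en-1-one (CNP0364726.1) | C/C=C(/C)C(=O)OC[C@]1(C)[C@@H]2[C@H]3C(=O)C=C(C)[C@@H]2[C@@]3(C)[C@H](OC(=O)/C(C)=C\C)C[C@H]1OC(C)=O | target

Total step count: 14. Longest linear sequence: 14 steps (1 to 22).

Steps most likely to fail

Step 8. The Michael addition may take place on the wrong face of the enone at C5, which would carry the ketone and the methyl-bearing alkene carbon into the wrong relation to C6/C7. The aldol closure may also start from the wrong methyl ketone, or the ring closure at the neopentyl β-carbon may be too slow. If the quinine-derived amine is mismatched, its quinidine-derived pseudo-enantiomer is the first change. The fallback changes the approach by fixing the aldol direction with an active methylene and running the Michael step under reversible Brønsted-acid conditions. It sets out from 8: Wittig reaction with ethyl 3-oxo-4-(triphenyl-λ5-phosphanylidene)butanoate should give the β-keto ester enone F1. Ozonolysis and NaBH(OAc)3 reduction as in step 7 should give the hydroxymethyl methyl ketone F2. TsOH (cat.) in toluene with azeotropic removal of water should effect the enol Michael addition and a Knoevenagel closure from the β-keto ester carbon, giving the 2-ethoxycarbonyl enone F3. Saponification with LiOH in aqueous THF and decarboxylation on acidification with AcOH at 50 °C come back to the route at 14.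

Step 11. The C9 ketone may be deprotonated toward C8 instead of C10, the C11 enolate may add to the C9 carbonyl, or the lithium aldolate may fragment by retro-aldol reaction. The fallback replaces the oxidative coupling by a polar 4-exo-tet enolate alkylation of the kind used in classical pinane syntheses. It sets out from 15: the C7 hydroxyl is capped with TESOTf/2,6-lutidine and the enone is brominated at C11 through its kinetic silyl dienol ether (LiN(SiMe3)2, TMSCl; then NBS) to give the bromo enone F4. Transketalisation with acetone catalysed by PdCl2(MeCN)2 frees the C9 ketone and gives the bromo diketone F5. KN(SiMe3)2 in THF at −78 to 0 °C should form the more substituted C10 enolate, which displaces the secondary bromide to give the caged triethylsilyl ether F6. Brief treatment with HF·pyridine at 0 °C, which removes the triethylsilyl group much faster than the tert-butyldiphenylsilyl group, comes back to the route at 17.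

Step 4. The coupling may give insufficient anti selectivity or the opposite absolute sense, and the branched, ketal-bearing alcohol may be dehydrogenated slowly. The fallback replaces the redox-triggered coupling by a chiral-acid-catalysed allylboration. It sets out from 5: oxidation with Dess–Martin periodinane gives the aldehyde F7. Allylboration with pinacol (E)-[4-(tert-butyldimethylsilyloxy)-3-methylbut-2-en-1-yl]boronate, catalysed by the enantiomer of the phosphoric acid TRIP that gives the (3R) carbinol, should give the mono-silyl ether F8 through a closed chair transition state in which the (E)-silyloxymethyl group ends anti to the new hydroxyl. TBAF in THF comes back to the route at 7.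

Further compounds
F1 | step 8 | ethyl (4E,6R,7R)-6-ethenyl-7-hydroxy-6-methyl-8-[2-(4-methylpent-4-en-2-yl)-1,3-dioxolan-2-yl]-3-oxooct-4-enoate | CCOC(=O)CC(=O)/C=C/[C@@](C)(C=C)[C@H](O)CC1(OCCO1)C(C)CC(C)=C
F2 | step 8 | ethyl (4E,6S,7R)-7-hydroxy-6-(hydroxymethyl)-6-methyl-3-oxo-8-[2-(4-oxopentan-2-yl)-1,3-dioxolan-2-yl]oct-4-enoate | CCOC(=O)CC(=O)/C=C/[C@@](C)(CO)[C@H](O)CC1(OCCO1)C(C)CC(C)=O
F3 | step 8 | 2-ethoxycarbonyl derivative of 14 (ester on C2 of the enone) | OC[C@]1(C)[C@@H]2CC(=O)C(C(=O)OCC)=C(C)[C@@H]2C(C)C3(OCCO3)C[C@H]1O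
F4 | step 11 | 11-bromo-7-(triethylsilyloxy) derivative of 15 | CC(C)(C)[Si](c1ccccc1)(c1ccccc1)OC[C@]1(C)[C@@H]2C(Br)C(=O)C=C(C)[C@@H]2C(C)C3(OCCO3)C[C@H]1O[Si](CC)(CC)CC
F5 | step 11 | 11-bromo-7-(triethylsilyloxy) derivative of 16 | CC(C)(C)[Si](c1ccccc1)(c1ccccc1)OC[C@]1(C)[C@@H]2C(Br)C(=O)C=C(C)[C@@H]2C(C)C(=O)C[C@H]1O[Si](CC)(CC)CC
F6 | step 11 | 7-O-triethylsilyl ether of 17 | CC(C)(C)[Si](c1ccccc1)(c1ccccc1)OC[C@]1(C)[C@@H]2[C@H]3C(=O)C=C(C)[C@@H]2[C@@]3(C)C(=O)C[C@H]1O[Si](CC)(CC)CC
F7 | step 4 | 2-[2-(4-methylpent-4-en-2-yl)-1,3-dioxolan-2-yl]acetaldehyde | O=CCC1(OCCO1)C(C)CC(C)=C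
F8 | step 4 | 1-O-tert-butyldimethylsilyl ether of 7 | CC(C)(C)[Si](C)(C)OC[C@@](C)(C=C)[C@H](O)CC1(OCCO1)C(C)CC(C)=C
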